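**Retrosynthetic overview**

1. Furan ring (closed last): the benzofuran is cut at O–C2 and C3–C3a to an (S)-configured silyl enyne and 1-(2,4-dihydroxy-5-iodophenyl)ethanone, which are joined by a tandem sila-Sonogashira coupling and 5-endo-dig annulation.
2. Stereocentre and its bond to the alkene: nickel-catalysed enantioconvergent decarboxylative vinylation of a racemic 2-(chromen-6-yl)propanoic N-hydroxyphthalimide ester with an (E)-bromoenyne made by carboalumination.
3. Pyran ring (closed first): the C2–C3 bond of the chromene is made by anodic decarboxylation of a 2-(2-vinylaryloxy)-2-methylpropanoic acid to an aryloxycarbenium ion that closes onto the vinyl group; the acid comes in two steps from 5-bromo-2-hydroxy-4-methoxybenzaldehyde.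
4. Enabling feature (chromene numbering): C2 of the pyran ring is a quaternary carbon bound to the ring oxygen O1, so it can be stored as an α-aryloxy acid and released as the cation O1=C2(+); C3=C4 is a styrene on the benzene ring of the chromene (ring A), whose C7 methoxy group (para to C4a) and O1 (ortho) stabilise the positive charge that the closure places on C4.
5. Ring order: pyran ring of the chromene (step 3), then furan ring of the benzofuran (step 11); both benzene rings are bought.

Key step: step 3

Assumption: in step 9 the antipode of the bis(oxazoline) ligand is used that delivers the S configuration; which antipode does so would be fixed on a model 2-arylpropanoate ester.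

**Route**

Step 1
Reactants: 1 5-bromo-2-hydroxy-4-methoxybenzaldehyde
Product: 2 4-bromo-2-ethenyl-5-methoxyphenol
Conditions: Ph3PCH3Br (2.5 equiv), KOtBu (2.5 equiv), THF, 0 °C to rt; aq NH4Cl
Reagents that add atoms: methyltriphenylphosphonium bromide, C[P+](c1ccccc1)(c1ccccc1)c1ccccc1.[Br-]
Why: Wittig methylenation, in which the first equivalent of ylide only forms the phenoxide and the excess converts the aldehyde into the vinyl group, should give the ortho-vinylphenol without touching the aryl bromide.

Step 2
Reactants: 2 4-bromo-2-ethenyl-5-methoxyphenol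
Product: 3 2-(4-bromo-2-ethenyl-5-methoxyphenoxy)-2-methylpropanoic acid
Conditions: BrC(CH3)2CO2H (3 equiv), NaOH (powder, 8 equiv), butan-2-one, 50 °C; cold dilute HCl
Reagents that add atoms: 2-bromo-2-methylpropanoic acid, CC(C)(Br)C(=O)O
Why: Williamson-type O-alkylation of the sodium phenoxide by 2-bromo-2-methylpropanoate (through its α-lactone), the standard route to 2-aryloxy-2-methylpropanoic acids, should install the quaternary carbon and its carboxyl handle in one step.

Step 3
Reactants: 3 2-(4-bromo-2-ethenyl-5-methoxyphenoxy)-2-methylpropanoic acid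
Product: 4 6-bromo-7-methoxy-2,2-dimethyl-2H-chromene
Conditions: graphite anode, Pt cathode, undivided cell, constant current (about 2.2 F/mol), 2,4,6-collidine (2 equiv), Bu4NPF6 (0.1 M), CH2Cl2–(CF3)2CHOH 9:1, 3 Å molecular sieves, 0.02 M, rt
Reagents that add atoms: none
Why: Proposed new method: anodic oxidation of the collidinium carboxylate of 3, directly or by way of the radical cation of the electron-rich ring A (a pseudo-Kolbe path), should expel CO2 and, after the second electron, leave the aryloxycarbenium ion ArO(+)=C(CH3)2, which is a 2-oxonia-hexatriene (C2=O1(+)–C8a=C4a–C4=C3) poised for closure. The closest known reaction type is the Hofer–Moest decarboxylation of α-alkoxy and α-aryloxy acids to oxocarbenium ions that are trapped by heteroatom nucleophiles, joined here to a Prins-type cation–olefin cyclisation; the nitrogen counterpart, closure of imines and iminium ions of 2-vinylanilines to dihydroquinolines, is known. The pyran ring should close in a 6-endo-trig mode (formally a 6π electrocyclisation) by attack of the terminal vinyl carbon C3 on C2, and the resulting chroman-4-yl cation should lose a C3 proton to collidine to give the C3=C4 alkene. No stereocentre is formed. The step needs C3 and not C4 to bond to C2, which the substrate secures because only attack through C3 places the charge on benzylic C4, para to the C7 methoxy group and ortho to O1, whereas closure through C4 would need a primary cation, and because the tertiary α-aryloxy radical is oxidised far more easily than the carboxylate, so that the cation and not the radical is the species that cyclises. Intramolecularity, high dilution and the non-nucleophilic medium should let ring closure outrun dimerisation of the styrene radical cation, capture of the carbenium ion or its deprotonation to an isopropenyl ether.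

Step 4
Reactants: 4 6-bromo-7-methoxy-2,2-dimethyl-2H-chromene
Product: 5 ethyl 2-(7-methoxy-2,2-dimethyl-2H-chromen-6-yl)propanoate (racemic)
Conditions: BrZnCH(CH3)CO2Et (1.5 equiv, stock solution from ethyl 2-bromopropanoate and Zn), Pd(dba)2 (2 mol %), P(t-Bu)3 (2 mol %), THF, rt
Reagents that add atoms: (1-ethoxy-1-oxopropan-2-yl)zinc bromide, CCOC(=O)C(C)[Zn]Br
Why: Palladium-catalysed α-arylation of a Reformatsky reagent (a Negishi-type coupling of a zinc ester enolate) runs under neutral conditions that the chromene tolerates, and the new stereocentre is deliberately formed as a racemate because step 9 is enantioconvergent.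

Step 5
Reactants: 5 ethyl 2-(7-methoxy-2,2-dimethyl-2H-chromen-6-yl)propanoate (racemic)
Product: 6 2-(7-methoxy-2,2-dimethyl-2H-chromen-6-yl)propanoic acid (racemic)
Conditions: LiOH·H2O (3 equiv), THF–MeOH–H2O, rt; cold 1 M HCl to pH 3
Reagents that add atoms: lithium hydroxide (hydroxide oxygen), [Li+].[OH-]
Why: Saponification of the unhindered ethyl ester should proceed at room temperature, the chromene being stable to base and the brief, cold acidification sparing the acid-sensitive electron-rich chromene.

Step 6
Reactants: 6 2-(7-methoxy-2,2-dimethyl-2H-chromen-6-yl)propanoic acid (racemic)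
Product: 7 1,3-dioxoisoindolin-2-yl 2-(7-methoxy-2,2-dimethyl-2H-chromen-6-yl)propanoate (racemic)
Conditions: N-hydroxyphthalimide (1.1 equiv), N,N'-diisopropylcarbodiimide (1.1 equiv), DMAP (10 mol %), CH2Cl2, rt
Reagents that add atoms: N-hydroxyphthalimide, O=C1c2ccccc2C(=O)N1O
Why: Carbodiimide-mediated (Steglich-type) esterification with N-hydroxyphthalimide should give the redox-active ester that serves as the radical precursor.

Step 7
Reactants: 8 1,4-bis(trimethylsilyl)buta-1,3-diyne
Product: 9 buta-1,3-diyn-1-yl(trimethyl)silane
Conditions: MeLi·LiBr (1.05 equiv), Et2O, rt; H2O; used as a dried solution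
Reagents that add atoms: none
Why: Nucleophilic desilylation by methyllithium at one silicon of the symmetrical diyne stops after the first cleavage because the lithium acetylide formed deactivates the second silyl alkyne, so that aqueous quench should give the mono-protected diyne.

Step 8
Reactants: 9 buta-1,3-diyn-1-yl(trimethyl)silane
Product: 10 [(3E)-4-bromo-3-methylbut-3-en-1-yn-1-yl](trimethyl)silane
Conditions: Me3Al (2.5 equiv), Cp2ZrCl2 (0.3 equiv), CH2Cl2, 0 °C to rt; then NBS, THF, −30 to 0 °C
Reagents that add atoms: trimethylaluminium, C[Al](C)C; N-bromosuccinimide, O=C1CCC(=O)N1Br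
Why: Zirconium-catalysed carboalumination (Negishi carboalumination) adds methyl and aluminium syn across the terminal alkyne with methyl at the internal carbon while the silylated alkyne stays inert, and bromodealumination with NBS occurs with retention, which should fix the E geometry of the trisubstituted alkene.

Step 9
Reactants: 7 1,3-dioxoisoindolin-2-yl 2-(7-methoxy-2,2-dimethyl-2H-chromen-6-yl)propanoate (racemic); 10 [(3E)-4-bromo-3-methylbut-3-en-1-yn-1-yl](trimethyl)silane (1.5 equiv)
Product: 11 [(3E,5S)-5-(7-methoxy-2,2-dimethyl-2H-chromen-6-yl)-3-methylhex-3-en-1-yn-1-yl](trimethyl)silane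
Conditions: NiBr2·diglyme (10 mol %), 2,2'-(cyclopropane-1,1-diyl)bis(3a,8a-dihydro-8H-indeno[1,2-d]oxazole) (single enantiomer, 12 mol %), tetrakis(dimethylamino)ethylene (TDAE, 1.5 equiv), NaI (0.5 equiv), TMSBr (1.0 equiv), DMA, −7 °C
Reagents that add atoms: none
Why: Nickel-catalysed enantioconvergent reductive cross-coupling of a redox-active ester with a vinyl bromide, a reaction type established for N-hydroxyphthalimide esters of 2-arylpropanoic acids, in which single-electron reduction releases CO2 and a planar benzylic radical (erasing the configuration of racemic 7), the bis(oxazoline)-bound vinylnickel species captures it, and reductive elimination from trivalent nickel should set the S centre under ligand control with retention of the E geometry of 10.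

Step 10
Reactants: 12 1-(2,4-dihydroxyphenyl)ethan-1-one
Product: 13 1-(2,4-dihydroxy-5-iodophenyl)ethan-1-one
Conditions: ICl (1.05 equiv), AcOH, rt
Reagents that add atoms: iodine monochloride, ClI
Why: Electrophilic aromatic iodination under acidic conditions should occur at C5, para to the chelated 2-hydroxyl and ortho to the 4-hydroxyl, and not at the hindered C3 between the two oxygens.

Step 11
Reactants: 11 [(3E,5S)-5-(7-methoxy-2,2-dimethyl-2H-chromen-6-yl)-3-methylhex-3-en-1-yn-1-yl](trimethyl)silane; 13 1-(2,4-dihydroxy-5-iodophenyl)ethan-1-one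
Product: 16 1-{6-hydroxy-2-[(2E,4S)-4-(7-methoxy-2,2-dimethyl-2H-chromen-6-yl)pent-2-en-2-yl]-1-benzofuran-5-yl}ethan-1-one, via terminal enyne 14 (not isolated), via ortho-alkynylphenol 15 (not isolated)
Conditions: CsF (2 equiv), PdCl2(PPh3)2 (5 mol %), CuI (10 mol %), Et3N, DMF, degassed, rt then 60 °C
Reagents that add atoms: none
Why: Tandem sila-Sonogashira coupling and heteroannulation, in which fluoride unmasks the alkyne in situ, palladium/copper catalysis joins it to the aryl iodide, and the hydroxyl ortho to the new alkyne (the other is chelated to the acetyl group and not adjacent) adds 5-endo-dig to close the furan ring, the stereocentre and the E-alkene not being involved.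

**Compound list**

1 | 5-bromo-2-hydroxy-4-methoxybenzaldehyde | COc1cc(O)c(C=O)cc1Br | starting material
2 | 4-bromo-2-ethenyl-5-methoxyphenol | COc1cc(O)c(C=C)cc1Br | intermediate
3 | 2-(4-bromo-2-ethenyl-5-methoxyphenoxy)-2-methylpropanoic acid | COc1cc(OC(C)(C)C(=O)O)c(C=C)cc1Br | intermediate
4 | 6-bromo-7-methoxy-2,2-dimethyl-2H-chromene | COc1cc2c(cc1Br)C=CC(C)(C)O2 | intermediate
5 | ethyl 2-(7-methoxy-2,2-dimethyl-2H-chromen-6-yl)propanoate (racemic) | COc1cc2c(cc1C(C)C(=O)OCC)C=CC(C)(C)O2 | intermediate
6 | 2-(7-methoxy-2,2-dimethyl-2H-chromen-6-yl)propanoic acid (racemic) | COc1cc2c(cc1C(C)C(=O)O)C=CC(C)(C)O2 | intermediate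
7 | 1,3-dioxoisoindolin-2-yl 2-(7-methoxy-2,2-dimethyl-2H-chromen-6-yl)propanoate (racemic) | COc1cc2c(cc1C(C)C(=O)ON1C(=O)c3ccccc3C1=O)C=CC(C)(C)O2 | intermediate
8 | 1,4-bis(trimethylsilyl)buta-1,3-diyne | C[Si](C)(C)C#CC#C[Si](C)(C)C | starting material
9 | buta-1,3-diyn-1-yl(trimethyl)silane | C[Si](C)(C)C#CC#C | intermediate
10 | [(3E)-4-bromo-3-methylbut-3-en-1-yn-1-yl](trimethyl)silane | Br/C=C(\C)C#C[Si](C)(C)C | intermediate
11 | [(3E,5S)-5-(7-methoxy-2,2-dimethyl-2H-chromen-6-yl)-3-methylhex-3-en-1-yn-1-yl](trimethyl)silane | COc1cc2c(cc1[C@@H](C)/C=C(\C)C#C[Si](C)(C)C)C=CC(C)(C)O2 | intermediate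
12 | 1-(2,4-dihydroxyphenyl)ethan-1-one | CC(=O)c1ccc(O)cc1O | starting material
13 | 1-(2,4-dihydroxy-5-iodophenyl)ethan-1-one | CC(=O)c1cc(I)c(O)cc1O | intermediate
14 | 7-methoxy-2,2-dimethyl-6-[(2S,3E)-4-methylhex-3-en-5-yn-2-yl]-2H-chromene | COc1cc2c(cc1[C@@H](C)/C=C(\C)C#C)C=CC(C)(C)O2 | intermediate
15 | 1-{2,4-dihydroxy-5-[(3E,5S)-5-(7-methoxy-2,2-dimethyl-2H-chromen-6-yl)-3-methylhex-3-en-1-yn-1-yl]phenyl}ethan-1-one | COc1cc2c(cc1[C@@H](C)/C=C(\C)C#Cc1cc(C(C)=O)c(O)cc1O)C=CC(C)(C)O2 | intermediate
16 | 1-{6-hydroxy-2-[(2E,4S)-4-(7-methoxy-2,2-dimethyl-2H-chromen-6-yl)pent-2-en-2-yl]-1-benzofuran-5-yl}ethan-1-one | COc1cc2c(cc1[C@@H](C)/C=C(\C)c1cc3cc(C(C)=O)c(O)cc3o1)C=CC(C)(C)O2 | target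

**Step count and risks**

Total step count: 11. Longest linear sequence: 8 steps (steps 1, 2, 3, 4, 5, 6, 9 and 11).

The three steps most likely to fail:

First, step 3 (proposed new method). The radical cation of the electron-rich styrene may dimerise or oligomerise before decarboxylation. The aryloxycarbenium ion may lose a proton or be hydrolysed faster than it cyclises. The chromene product may be oxidised further as conversion rises. The fallback uses known chemistry, sets out from 2 and returns at 4. Palladium-catalysed O-(1,1-dimethylallyl)ation of phenol 2 with methyl 2-methylbut-3-en-2-yl carbonate (Pd(PPh3)4, THF, 0 °C) should give 1-bromo-5-ethenyl-2-methoxy-4-[(2-methylbut-3-en-2-yl)oxy]benzene F1. Ring-closing metathesis of this diene with the second-generation Grubbs catalyst RuCl2(=CHPh)(H2IMes)(PCy3) in CH2Cl2 at 40 °C should give 4, the pyran ring then being closed at C3=C4.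

Second, step 9. Capture of the hindered, electron-rich benzylic radical by a vinylnickel species that carries a cis-β-methyl group may be slow. This would lead to radical dimerisation or reduction and to eroded enantioselectivity, and the enyne may also bind the zerovalent nickel. The fallback sets out from 4 and returns at 14. Suzuki–Miyaura coupling of 4 with K[CH2=CHBF3] (PdCl2(dppf), Cs2CO3, THF–H2O, 70 °C) should give 6-ethenyl-7-methoxy-2,2-dimethyl-2H-chromene F2. Rhodium-catalysed asymmetric hydroformylation of the vinylarene (Rh(acac)(CO)2, a bis(diazaphospholane) ligand of the appropriate antipode, CO/H2) should give the branched aldehyde (2R)-2-(7-methoxy-2,2-dimethyl-2H-chromen-6-yl)propanal F3. Wittig olefination with 2-(triphenylphosphoranylidene)propanal (toluene, 60 °C) should give (2E,4S)-4-(7-methoxy-2,2-dimethyl-2H-chromen-6-yl)-2-methylpent-2-enal F4. Ohira–Bestmann homologation (dimethyl (1-diazo-2-oxopropyl)phosphonate, K2CO3, MeOH, 0 °C) should then give terminal enyne 14, which would enter step 11 without CsF.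

Third, step 11. After in situ desilylation the terminal enyne may homocouple (Glaser-type). The ortho-alkynylphenol may also cyclise incompletely, because the para-acetyl group lowers the nucleophilicity of the phenoxide. The fallback sets out from 11 and 13 and returns at 15 and then 16. Separate desilylation of 11 (K2CO3, MeOH, rt) should give isolated 14. Acetylation of 13 (Ac2O, pyridine) should give 4-acetyl-6-iodo-1,3-phenylene diacetate F5. Sonogashira coupling of 14 with F5 at room temperature (PdCl2(PPh3)2, CuI, Et3N, THF) should give 4-acetyl-6-[(3E,5S)-5-(7-methoxy-2,2-dimethyl-2H-chromen-6-yl)-3-methylhex-3-en-1-yn-1-yl]-1,3-phenylene diacetate F6. Methanolysis (K2CO3, MeOH) should give 15, and a separate π-acid-catalysed 5-endo-dig cycloisomerisation (PtCl2, 5 mol %, toluene, 80 °C) should give 16.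

Further compounds
F1 | step 3 | 1-bromo-5-ethenyl-2-methoxy-4-[(2-methylbut-3-en-2-yl)oxy]benzene | COc1cc(OC(C)(C)C=C)c(C=C)cc1Br
F2 | step 9 | 6-ethenyl-7-methoxy-2,2-dimethyl-2H-chromene | COc1cc2c(cc1C=C)C=CC(C)(C)O2
F3 | step 9 | (2R)-2-(7-methoxy-2,2-dimethyl-2H-chromen-6-yl)propanal | COc1cc2c(cc1[C@@H](C)C=O)C=CC(C)(C)O2
F4 | step 9 | (2E,4S)-4-(7-methoxy-2,2-dimethyl-2H-chromen-6-yl)-2-methylpent-2-enal | COc1cc2c(cc1[C@@H](C)/C=C(\C)C=O)C=CC(C)(C)O2
F5 | step 11 | 4-acetyl-6-iodo-1,3-phenylene diacetate | CC(=O)Oc1cc(OC(C)=O)c(C(C)=O)cc1I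
F6 | step 11 | 4-acetyl-6-[(3E,5S)-5-(7-methoxy-2,2-dimethyl-2H-chromen-6-yl)-3-methylhex-3-en-1-yn-1-yl]-1,3-phenylene diacetate | COc1cc2c(cc1[C@@H](C)/C=C(\C)C#Cc1cc(C(C)=O)c(OC(C)=O)cc1OC(C)=O)C=CC(C)(C)O2
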